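**Retrosynthetic overview**
1. Target 13 ⇐ tris-MOM flavan 12 (global acetal removal last). Ring C, the pyran, is the only ring closed in the route, by C2–O1 Mitsunobu etherification with inversion from the (R)-carbinol 11.
2. The C2 stereocentre comes from Ru-catalysed asymmetric transfer hydrogenation of the 1,3-diarylpropan-1-one 10.
3. Key C4–C4a bond: the ketone β-carbon is made the nucleophile (palladium homoenolate from 1-arylcyclopropanol 8) and joined to the aryl bromide carbon of the fully substituted ring A phenol 5.
4. Fragment 8 comes from Kulinkovich cyclopropanation of the MOM-protected benzoate 7. Fragment 5 comes from phloroglucinol by bis-MOM protection, ortho-bromination and ortho-C-prenylation, so that only O1 is free and cyclisation can give only the 8-prenyl isomer.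
5. Ring order: rings A and B are bought aromatic; the cyclopropane is made in step 5 and opened in step 6; ring C is closed in step 8.

Assumption: phloroglucinol and methyl 3-hydroxy-5-methoxybenzoate are the purchased starting materials; flavan numbering (O1, C2–C4, C4a–C8a) is used for ring positions. The target SMILES is read as the (2S)-flavan.

**Step 1**
Reactants: 1 phloroglucinol
Product: 2 3,5-bis(methoxymethoxy)phenol
Conditions: MOMCl (2.0 equiv), K2CO3 (2.5 equiv), acetone, 0 °C → rt
Reagents that add atoms: chloromethyl methyl ether (MOMCl), COCCl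
Why: Statistical Williamson-type O-alkylation of the threefold-symmetric triol, which with two equivalents of MOMCl gives mainly the bis-acetal (mono- and tris-ethers are separated and recycled); no stereocentre.

**Step 2**
Reactants: 2 3,5-bis(methoxymethoxy)phenol
Product: 3 2-bromo-3,5-bis(methoxymethoxy)phenol
Conditions: NBS (1.0 equiv), i-Pr2NH (10 mol %), CH2Cl2, −78 → 0 °C
Reagents that add atoms: N-bromosuccinimide, O=C1CCC(=O)N1Br
Why: Amine-catalysed ortho-selective electrophilic aromatic bromination of a phenol, in which hydrogen-bond-directed delivery puts bromine at C2 next to the OH and not at the crowded C4 between the two MOM ethers, and one equivalent at low temperature stops at the monobromide; no stereocentre.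

**Step 3**
Reactants: 3 2-bromo-3,5-bis(methoxymethoxy)phenol
Product: 5 2-bromo-3,5-bis(methoxymethoxy)-6-(3-methylbut-2-en-1-yl)phenol, via sodium 2-bromo-3,5-bis(methoxymethoxy)phenoxide 4 (not isolated)
Conditions: NaH (1.05 equiv), toluene, 0 °C; then prenyl bromide (1.1 equiv), rt
Reagents that add atoms: prenyl bromide (1-bromo-3-methylbut-2-ene), CC(C)=CCBr
Why: Ortho-C-alkylation of a phenoxide, in which the tight sodium ion pair 4 in non-polar toluene shields oxygen and directs prenyl bromide to the only free ortho carbon (C-alkylation then tautomerisation) while the para carbon is blocked by two flanking MOM ethers; no stereocentre.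

**Step 4**
Reactants: 6 methyl 3-hydroxy-5-methoxybenzoate
Product: 7 methyl 3-methoxy-5-(methoxymethoxy)benzoate
Conditions: MOMCl (1.3 equiv), K2CO3 (2 equiv), acetone, rt
Reagents that add atoms: chloromethyl methyl ether (MOMCl), COCCl
Why: Williamson-type O-alkylation of the single phenol as its MOM acetal, chosen so that all three phenol protecting groups fall in one final operation; no stereocentre.

**Step 5**
Reactants: 7 methyl 3-methoxy-5-(methoxymethoxy)benzoate
Product: 8 1-[3-methoxy-5-(methoxymethoxy)phenyl]cyclopropan-1-ol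
Conditions: EtMgBr (3 equiv), Ti(OiPr)4 (0.3 equiv), THF, 0 °C → rt; aq. NH4Cl
Reagents that add atoms: ethylmagnesium bromide, CC[Mg]Br
Why: Kulinkovich cyclopropanation, in which the titanium-bound ethylene unit generated from EtMgBr and catalytic Ti(OiPr)4 adds twice to the ester carbonyl as a 1,2-dicarbanion to give the 1-arylcyclopropanol (a stored ketone homoenolate), the aryl MOM and methyl ethers being inert to the Grignard reagent; no stereocentre.

**Step 6 (key step)**
Reactants: 5 2-bromo-3,5-bis(methoxymethoxy)-6-(3-methylbut-2-en-1-yl)phenol; 8 1-[3-methoxy-5-(methoxymethoxy)phenyl]cyclopropan-1-ol (1.3 equiv)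
Product: 10 3-[2-hydroxy-4,6-bis(methoxymethoxy)-3-(3-methylbut-2-en-1-yl)phenyl]-1-[3-methoxy-5-(methoxymethoxy)phenyl]propan-1-one, via palladium homoenolate 9 (not isolated)
Conditions: Pd(OAc)2 (5 mol %), XPhos (10 mol %), Cs2CO3 (3 equiv), toluene, 80 °C
Reagents that add atoms: none
Why: Palladium-catalysed ring-opening cross-coupling of a cyclopropanol with an aryl bromide (ketone homoenolate arylation), in which oxidative addition of zerovalent palladium into the C–Br bond of 5, alkoxide exchange with 8 and strain-driven β-carbon elimination give homoenolate 9, whose ketone β-carbon (an acceptor carbon in ordinary enone chemistry) acts as the nucleophile toward the aryl halide carbon, and the bulky XPhos ligand favours C(sp2)–C(sp3) reductive elimination over β-hydride elimination; no stereocentre.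

**Step 7**
Reactants: 10 3-[2-hydroxy-4,6-bis(methoxymethoxy)-3-(3-methylbut-2-en-1-yl)phenyl]-1-[3-methoxy-5-(methoxymethoxy)phenyl]propan-1-one
Product: 11 (1R)-3-[2-hydroxy-4,6-bis(methoxymethoxy)-3-(3-methylbut-2-en-1-yl)phenyl]-1-[3-methoxy-5-(methoxymethoxy)phenyl]propan-1-ol
Conditions: RuCl[(R,R)-TsDPEN](p-cymene) (2 mol %), HCO2H/Et3N (5:2), EtOAc, 35 °C
Reagents that add atoms: none
Why: Noyori asymmetric transfer hydrogenation, in which the (R,R)-TsDPEN ruthenium hydride reduces the aryl alkyl ketone on the face fixed by the aryl/p-cymene CH–π contact to give the (R)-carbinol (the sense known for acetophenone-type ketones, high ee expected) without touching the prenyl alkene, the MOM ethers or the free phenol.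

**Step 8**
Reactants: 11 (1R)-3-[2-hydroxy-4,6-bis(methoxymethoxy)-3-(3-methylbut-2-en-1-yl)phenyl]-1-[3-methoxy-5-(methoxymethoxy)phenyl]propan-1-ol
Product: 12 (2S)-2-[3-methoxy-5-(methoxymethoxy)phenyl]-5,7-bis(methoxymethoxy)-8-(3-methylbut-2-en-1-yl)chromane
Conditions: PPh3 (1.5 equiv), DIAD (1.5 equiv), THF (0.02 M), 0 °C → rt
Reagents that add atoms: none
Why: Intramolecular Mitsunobu etherification, in which the only free phenol (O1, between the side chain and the prenyl group) displaces the activated benzylic hydroxyl in a 6-exo SN2 step with clean inversion, turning the (R)-carbinol into the (2S)-chroman, the meta-oxygenated ring B giving no SN1 leakage and the MOM ethers on O5 and O7 fixing the prenyl group at C8.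

**Step 9**
Reactants: 12 (2S)-2-[3-methoxy-5-(methoxymethoxy)phenyl]-5,7-bis(methoxymethoxy)-8-(3-methylbut-2-en-1-yl)chromane
Product: 13 (2S)-2-(3-hydroxy-5-methoxyphenyl)-8-(3-methylbut-2-en-1-yl)chromane-5,7-diol
Conditions: HCl (3 M aq.)/MeOH (1:5), 40 °C, 2–3 h, monitored
Reagents that add atoms: none
Why: Acid-catalysed acetal methanolysis removes the three MOM groups, the C2–O bond staying intact because ring B has its oxygens meta to the benzylic carbon (so the stereocentre is kept) and the short mild treatment leaving the prenyl group uncyclised.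

**Compound list**
1 | phloroglucinol (benzene-1,3,5-triol) | Oc1cc(O)cc(O)c1 | starting material
2 | 3,5-bis(methoxymethoxy)phenol | COCOc1cc(O)cc(OCOC)c1 | intermediate
3 | 2-bromo-3,5-bis(methoxymethoxy)phenol | Oc1cc(OCOC)cc(OCOC)c1Br | intermediate
4 | sodium 2-bromo-3,5-bis(methoxymethoxy)phenoxide | [Na+].[O-]c1cc(OCOC)cc(OCOC)c1Br | intermediate (not isolated)
5 | 2-bromo-3,5-bis(methoxymethoxy)-6-(3-methylbut-2-en-1-yl)phenol | Oc1c(CC=C(C)C)c(OCOC)cc(OCOC)c1Br | intermediate
6 | methyl 3-hydroxy-5-methoxybenzoate | COC(=O)c1cc(O)cc(OC)c1 | starting material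
7 | methyl 3-methoxy-5-(methoxymethoxy)benzoate | COC(=O)c1cc(OC)cc(OCOC)c1 | intermediate
8 | 1-[3-methoxy-5-(methoxymethoxy)phenyl]cyclopropan-1-ol | OC1(CC1)c1cc(OC)cc(OCOC)c1 | intermediate
9 | palladium homoenolate: [2-hydroxy-4,6-bis(methoxymethoxy)-3-(3-methylbut-2-en-1-yl)phenyl]{3-[3-methoxy-5-(methoxymethoxy)phenyl]-3-oxopropyl}palladium (divalent palladium, XPhos ligand not drawn) | O=C(CC[Pd]c1c(O)c(CC=C(C)C)c(OCOC)cc1OCOC)c1cc(OC)cc(OCOC)c1 | intermediate (not isolated)
10 | 3-[2-hydroxy-4,6-bis(methoxymethoxy)-3-(3-methylbut-2-en-1-yl)phenyl]-1-[3-methoxy-5-(methoxymethoxy)phenyl]propan-1-one | O=C(CCc1c(O)c(CC=C(C)C)c(OCOC)cc1OCOC)c1cc(OC)cc(OCOC)c1 | intermediate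
11 | (1R)-3-[2-hydroxy-4,6-bis(methoxymethoxy)-3-(3-methylbut-2-en-1-yl)phenyl]-1-[3-methoxy-5-(methoxymethoxy)phenyl]propan-1-ol | O[C@H](CCc1c(O)c(CC=C(C)C)c(OCOC)cc1OCOC)c1cc(OC)cc(OCOC)c1 | intermediate
12 | (2S)-2-[3-methoxy-5-(methoxymethoxy)phenyl]-5,7-bis(methoxymethoxy)-8-(3-methylbut-2-en-1-yl)chromane | COCOc1cc(OC)cc([C@@H]2CCc3c(OCOC)cc(OCOC)c(CC=C(C)C)c3O2)c1 | intermediate
13 | (2S)-2-(3-hydroxy-5-methoxyphenyl)-8-(3-methylbut-2-en-1-yl)chromane-5,7-diol | COc1cc(O)cc([C@@H]2CCc3c(O)cc(O)c(CC=C(C)C)c3O2)c1 | target

**Step count**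
Total: 9 steps. Longest linear sequence: 7 steps (steps 1, 2, 3, 6, 7, 8, 9 from phloroglucinol); the ring B branch (steps 4 and 5) joins at step 6.

**Three steps most likely to fail, with fallbacks**

Step 6 (homoenolate arylation). The aryl bromide is electron-rich, flanked on both sides and carries a free ortho phenol, so oxidative addition is slow and homoenolate 9 may lose β-hydride to give the enone and reduced arene. Fallback, setting out from 8 and 5 and coming back at 10: make that enone on purpose by oxidising cyclopropanol 8 to the aryl vinyl ketone 1-[3-methoxy-5-(methoxymethoxy)phenyl]prop-2-en-1-one F1 (Pd(OAc)2 cat., pyridine, O2, toluene, 80 °C). Then join F1 to bromophenol 5 by a reductive Heck reaction (conjugate hydroarylation: Pd(OAc)2, PPh3, HCO2Na, Bu4NCl, DMF, 80 °C), which gives ketone 10 directly. The route continues with step 7.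

Step 3 (ortho-C-prenylation). O-alkylation and double alkylation compete with C-alkylation of the bromophenoxide. Fallback, setting out from 3 and coming back at 5: O-allylate 3 with methyl 2-methylbut-3-en-2-yl carbonate under Pd(PPh3)4 catalysis (THF, 0 °C, too cold for insertion into the hindered C–Br bond) to the tertiary allyl ether 2-bromo-3,5-bis(methoxymethoxy)phenyl 2-methylbut-3-en-2-yl ether F2. Heating F2 (toluene, 90 °C) then triggers an aromatic Claisen rearrangement, which moves the allyl unit with transposition onto the only free ortho carbon and gives 5.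

Step 2 (mono-ortho-bromination). Para bromination at C4 or dibromination may lower the yield of 3. Fallback, setting out from 2 and coming back at 3: carbamoylate 2 (ClCONEt2, K2CO3, MeCN, 60 °C) to 3,5-bis(methoxymethoxy)phenyl N,N-diethylcarbamate F3. Directed ortho-lithiation (s-BuLi, TMEDA, THF, −78 °C) at the carbon between the carbamate and a MOM ether gives the aryllithium 2-lithio-3,5-bis(methoxymethoxy)phenyl N,N-diethylcarbamate F4, which is quenched cold with BrCH2CH2Br to 2-bromo-3,5-bis(methoxymethoxy)phenyl N,N-diethylcarbamate F5. Carbamate cleavage (NaOH, EtOH/H2O, 70 °C) returns 3.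

**Further compounds**
F1 | step 6 | 1-[3-methoxy-5-(methoxymethoxy)phenyl]prop-2-en-1-one | C=CC(=O)c1cc(OC)cc(OCOC)c1
F2 | step 3 | 2-bromo-3,5-bis(methoxymethoxy)phenyl 2-methylbut-3-en-2-yl ether | C=CC(C)(C)Oc1cc(OCOC)cc(OCOC)c1Br
F3 | step 2 | 3,5-bis(methoxymethoxy)phenyl N,N-diethylcarbamate | CCN(CC)C(=O)Oc1cc(OCOC)cc(OCOC)c1
F4 | step 2 | 2-lithio-3,5-bis(methoxymethoxy)phenyl N,N-diethylcarbamate | CCN(CC)C(=O)Oc1cc(OCOC)cc(OCOC)c1[Li]
F5 | step 2 | 2-bromo-3,5-bis(methoxymethoxy)phenyl N,N-diethylcarbamate | CCN(CC)C(=O)Oc1cc(OCOC)cc(OCOC)c1Br
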